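All runs stem from a simulated flask for an exercise, and the scatter is random.

The easy step came first. In these flasks substrate and partner give target over a free catalyst, so I divided the target in the earliest useful readings by their time. At 1.00 min the grey run gave 2.55 mM min⁻¹, and at 2.00 min the teal run gave 2.60 mM min⁻¹, although teal held twice the substrate. I called the grey reading the turnover ceiling: the rate of target read with partner near its charge, and since the two readings agreed within their scatter, I took it as zero order in substrate.

| run | time / min | target / % | substrate / % |
|---|---|---|---|
| teal | 2.00 | 52 | 6 |
| teal | 5.00 | 60 | 1 |
| teal | 10.0 | 59 | 4 |
| teal | 25.0 | 60 | 3 |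
| grey | 0.200 | 10 | 74 |
| grey | 0.500 | 26 | 50 |
| grey | 1.00 | 51 | 20 |
| grey | 2.50 | 79 | 0 |

(each reading ± 2 percentage points)

all flasks: free catalyst 1.5 mM
- teal: substrate 10 mM; partner 18 mM; run made earlier
- grey: substrate 5 mM; partner 18 mM; run made earlier
- dawn: substrate 10 mM; partner 18.0 mM (fed, over 2.0 min); all else is in the flask from the start; the feed brings no volume worth counting; time 25 min
- noon: substrate 10 mM; partner 18.0 mM (fed, over 20 min); all else is in the flask from the start; the feed brings no volume worth counting; time 25 min
- winter: substrate 10 mM (fed, over 20 min); partner 18.0 mM; all else is in the flask from the start; the feed brings no volume worth counting; time 25 min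
- midnight: substrate 10 mM; partner 18.0 mM; everything together at the start; time 25 min

1. the best flask by amount of target, in percent of the substrate charged; "all alike" if 1.5 percentage points covers them all (dawn / noon / winter / midnight / all alike)
2. amount of target at the end, in percent of the substrate charged, dawn
3. amount of target at the end, in percent of the substrate charged, noon
4. amount of target at the end, in percent of the substrate charged, winter
5. amount of target at the end, in percent of the substrate charged, midnight



From that reading I built a ladder of times. On the first rung, I reckoned that one catalyst load took 0.588 min at the ceiling. On the next, teal's substrate stood at 6% after 2.00 min, sooner than the 3.92 min the ceiling needs for that charge, so a second drain ran beside the catalyst. Teal finally lost 4.00 mM and grey 1.05 mM, a factor of 3.81 for a doubled charge, so by these readings the drain took a larger share of the larger charge, and I read it as running harder the higher substrate stood, without fixing its order. The last rungs were the feed of 20 min and the time of 25 min. Winter's feed of 0.500 mM min⁻¹ stood at a ratio of 0.196 to the ceiling, so I took the catalyst's uptake as keeping pace with the feed and expected a low, steady substrate level that starved the drain. I therefore put winter first. Midnight has teal's charges, so I expected teal's 60%. Partner never varied in these runs, so they gave me no ceiling for dawn or noon.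

The forecast named winter, saying “Feeding substrate slowly keeps its level”, and gave dawn 53%, noon 25%, winter 90% and midnight 60%.

The flasks gave dawn 42.5%, noon 23.7%, winter 99.3% and midnight 58.7%, so winter was best.

    substrate + catalyst intermediate A → catalyst intermediate B (k = 42.1 M⁻¹ s⁻¹)
    substrate → decomposition product (k = 8.16 × 10⁻⁶ s⁻¹)
    partner + free catalyst → catalyst intermediate A (k = 6.98 M⁻¹ s⁻¹)
    2 substrate → self-condensation product (k = 1.10 M⁻¹ s⁻¹)
    catalyst intermediate C ⇌ free catalyst + target (K = 0.00499 M, k = 0.166 s⁻¹)
    catalyst intermediate B → catalyst intermediate C (k = 3.48 s⁻¹)

At the end of its feed, winter held 1.90% substrate and 0.657% self-condensation product, against 76.2% of that product in noon at the end of its own feed. With the self-condensation step taken away, the gap between winter and noon shrank from 76 percentage points to 0.33 points, the largest single effect tried. The neighbour of winter charged with 25 mM substrate was fed at 1.25 mM min⁻¹, a ratio of 0.490 to the ceiling, but with 0.720 equiv of partner as limiting reagent it ended at 64.5% target, with 4.0% of its partner left and 28.6% self-condensation product.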